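Remark: lignan numbering is used throughout (ring O–C7–C8–C8'–C9', arm C9 on C8, arm C7' on C8'). The target is taken as drawn, (7R,8S,8'S), i.e. the 9-O-(4-hydroxybenzoate) of (7R,8S,8'S)-lariciresinol. 4-(Benzyloxy)-3-methoxybenzaldehyde, the benzyl ether of vanillin, is treated as a catalogue compound.

## The problem

Agastinol is a 7,9'-epoxylignan: one tetrahydrofuran ring O–C7–C8–C8'–C9' carrying a guaiacyl group on C7, an acyloxymethyl arm (C9) on C8 and a guaiacylmethyl arm (C7') on C8'. Nothing is fused or bridged, so the difficulty lies in three contiguous stereocentres (7R,8S,8'S) on a flexible five-membered ring: the aryl group is trans to the C9 arm, and the C9 and C7' arms are cis. The 8,8'-cis relationship cannot be repaired afterwards, because neither centre is epimerisable in the target and cis is the less stable arrangement; it has to be built in by the bond-forming event. C7, in contrast, is a p-oxygenated benzylic ether carbon that acid can equilibrate towards the 7,8-trans arrangement wanted here, so C8/C8' should control and C7 may follow. The two one-carbon arms must end up different (an esterified CH2O and a CH2–aryl) and are best made different from the start. Fragile points are the benzylic C7–O bond (ionised by acid, cleaved by prolonged hydrogenolysis), three phenols, and an aryl ester that would not survive organometallics, hydride or base and so has to go on last, at the only aliphatic hydroxyl. The feature that invites a cycloaddition is that C7–O–C9' is a masked carbonyl ylide, ArCH=O(+)–CH2(−), while C8–C8' with its two cis arms is the alkene of a butenolide whose carbonyl carbon (C9) and acetal carbon (C7') already differ in oxidation level and whose acetal oxygen can carry a chiral group that controls the face.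

## Retrosynthesis

**C9–O (ester).** Cutting the alkyl C9–O bond of agastinol 21 gives (7R,8S,8'S)-lariciresinol 19 and 4-hydroxybenzoic acid 20. Carrying the ester through earlier steps would expose it to Grignard, borane and hydrogenolysis chemistry, and acylating a protected triol would add protection steps. The forward reaction must select one aliphatic hydroxyl among four OH groups; a Mitsunobu reaction does this by mechanism, since only the aliphatic alcohol is activated and only the carboxylic acid is acidic enough to be the nucleophile.

**C9 oxidation level.** Alcohol 19 is traced to carboxylic acid 18. No skeletal bond is cut, but the step is needed because the ring-forming reaction delivers C9 as a carbonyl. Borane is asked to reduce an acid in the presence of phenols and a benzylic ether.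

**C7'–H and the O-benzyl bonds.** Acid 18 is traced to the bis-benzyl-protected γ-aryl lactone 17. One hydrogenolysis cleaves the benzylic lactone C7'–O bond, which frees C9 as the acid and leaves C7' as CH2, and removes both benzyl ethers. This is preferred to a separate deoxygenation of a benzylic alcohol because the lactone is the natural resting state of the hydroxy acid and an acyloxy group is the most easily hydrogenolysed benzylic substituent. The forward step must spare the benzylic C7–O ether.

**C7'–aryl.** Lactone 17 is cut between C7' and its aryl ring, giving lactol 12 (a masked aldehyde at C7' next to a C9 acid) and the aryl Grignard reagent 15, made from bromide 14 and ultimately from 4-bromo-2-methoxyphenol 13. The cut uses the aldehyde oxidation level that C7' already has and puts no demand on the new carbinol centre, which is removed later; the ring-opened adduct is hydroxy acid 16.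

**Acetal C7'–O.** Lactol 12 comes from menthyl acetal 11 by hydrolysis, which also returns the auxiliary.

**C7–C8 and C8'–C9' (ring formation).** Cycloadduct 11 is cut across both bonds into carbonyl ylide 10 and (5R)-5-menthyloxyfuranone 9. This removes the ring, two skeletal bonds and all three stereocentres at once, and leaves an achiral dipole and a crystalline chiral butenolide. The ylide is generated from chloromethyl α-silylbenzyl ether 4 with fluoride. The forward reaction must be regioselective (benzylic terminus to the α-carbon), anti to the menthyloxy group, and exo for the aryl group. Benzyl is chosen for the phenol because it survives fluoride, where a silyl ether would not.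

**Ylide precursor.** Chloride 4 comes from methylthiomethyl ether 3 (S-to-Cl exchange), 3 from α-silyl alcohol 2, and 2 from aldehyde 1 by silyl anion addition. The two-step chloromethylation is chosen over formaldehyde/HCl because 2 is a p-alkoxybenzylic alcohol that strong acid would ionise.

**Dipolarophile.** Furanone 9 comes from 5-hydroxyfuranone 7 and (−)-menthol 8 by acetalisation and crystallisation; 7 comes from furfural 5 by photo-oxygenation through endoperoxide 6.

## Roads not taken

Alternative 1: The cut goes through C7–C8 and the O–C9' bond of a lactone in which C9' is still a carbonyl and C7' an exocyclic methylene. Forward, aldehyde A1 and the γ-substituted 2-carboxyallylboronate A2 would combine under a chiral acid catalyst: allylboration through a closed six-membered transition state makes C7–C8, and the new hydroxyl lactonises onto the ester to give the trans α-methylene lactone A3 with C7 and C8 set. The second aryl group would then be added to the methylene carbon, C8' set by protonation of the resulting enolate, and the lactone carbonyl reduced to the ether CH2.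
- Merits: catalytic enantiocontrol without an auxiliary, C7 and C8 fixed together in a well-understood transition state, and a short sequence.
- Weak points: A1 is an electron-rich, deactivated aldehyde and γ-substituted boronates such as A2 are the slow class for acid-catalysed allylboration. The 8,8'-cis arrangement would rest on a kinetic protonation giving the less stable epimer at a carbon α to a carbonyl. C9' must be taken from lactone to ether with Lewis acid/hydride chemistry next to the ionisable benzylic C7–O bond.
- Comparison: this road is better in catalyst economy and in not depending on an untested regiochemistry. The chosen plan sets against it that the cis C8/C8' pair is dictated by alkene geometry in a suprafacial addition, that C9' enters at the ether oxidation level, and that the auxiliary is a recoverable terpene alcohol.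

Alternative 2: Three bonds are cut at once: O–C7, C8–C8' and C7'–aryl. Forward, the alkoxide of propargyl alcohol A4 adds to arylidene malonate A5 (oxa-Michael); the malonate anion then attacks the alkyne activated by the arylpalladium(II) species from aryl iodide A6 (anti carbopalladation, 5-exo-dig), and reductive elimination gives benzylidene tetrahydrofuran A7. Mono-decarboxylation, hydrogenation of the benzylidene group and reduction of the remaining ester would follow.
- Merits: the most convergent assembly of the four roads; ring, both aryl groups and almost all carbons arrive in one step from three simple achiral pieces. In convergence and probably in step count it beats the chosen plan.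
- Weak points: C7 is created in a reversible oxa-Michael step with nothing to bias it, so the absolute configuration needs a resolution or a chiral variant that has not been established. The quaternary malonate carbon must be cut down under hot dealkoxycarbonylation conditions. C8' would be set by hydrogenating an exocyclic alkene whose facial bias comes only from remote substituents, with hydrogenolysis of benzylic C7–O as a competitor.
- Comparison: the chosen plan gives up some convergence and gains absolute control from the first ring-forming step and a relative configuration that does not rest on a late hydrogenation.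

Alternative 3: C8–C9 and C8'=C7' are cut on a preformed lactone; no ring is closed in the key step. Forward, the cuprate derived from silylmethyl Grignard reagent A9 adds to C8 of γ-aryl butenolide A8 anti to the C7 aryl group, and the enolate condenses with aldehyde A1 (aldol, then elimination in the same flask) to give arylidene lactone A10. Hydrogenation anti to the C8 arm would give the cis C8/C8' pair, Tamao–Fleming oxidation would reveal the C9 hydroxyl, and the lactone would be reduced to the ether.
- Merits: every bond forms with unambiguous regiochemistry, stereochemistry is relayed C7→C8→C8' from one centre, and each reaction type is well established. In regiochemical certainty it is better than the chosen plan.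
- Weak points: A8 must be enantioenriched, and its C7–H is both benzylic and vinylogously acidic, so racemisation under the basic organometallic step is a real threat. The hydrogenation must be run on a γ-aryl lactone whose benzylic C7–O bond has to survive. The lactone-to-ether reduction is needed again.
- Comparison: in the chosen plan the benzylic lactone bond that hydrogenolysis attacks is the one meant to break, C9' is never a carbonyl, and the absolute configuration comes from a crystalline auxiliary; the price is the regiochemical uncertainty of the dipole.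

Key step: step 6

## Route

Step 1
Reactants: 1 4-(benzyloxy)-3-methoxybenzaldehyde
Product: 2 rac-[4-(benzyloxy)-3-methoxyphenyl](trimethylsilyl)methanol
Conditions: Me3SiLi (from Me3SiSiMe3, MeLi, HMPA, 0 °C), THF, −78 °C; AcOH, −78 °C
Reagents that add atoms: hexamethyldisilane (source of Me3SiLi), C[Si](C)(C)[Si](C)(C)C
Why: 1,2-addition of a silyl anion (trimethylsilyllithium) to an aryl aldehyde gives the α-silyl carbinol; the electron-rich ring, the lithium counter-ion and the cold acidic quench hold back the Brook (C→O) silyl shift. The new centre is racemic, which is harmless because it becomes the planar ylide carbon.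

Step 2
Reactants: 2 rac-[4-(benzyloxy)-3-methoxyphenyl](trimethylsilyl)methanol
Product: 3 rac-{[4-(benzyloxy)-3-methoxyphenyl][(methylsulfanyl)methoxy]methyl}trimethylsilane
Conditions: Me2S, (BzO)2, MeCN, 0 °C
Reagents that add atoms: dimethyl sulfide, CSC
Why: Methylthiomethylation of an alcohol with dimethyl sulfide and benzoyl peroxide (Pummerer-type transfer of a CH2SMe unit) needs neither strong base nor strong acid, so neither the Brook-prone alkoxide nor the p-alkoxybenzylic cation is generated.

Step 3
Reactants: 3 rac-{[4-(benzyloxy)-3-methoxyphenyl][(methylsulfanyl)methoxy]methyl}trimethylsilane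
Product: 4 rac-chloromethyl [4-(benzyloxy)-3-methoxyphenyl](trimethylsilyl)methyl ether
Conditions: SO2Cl2 (1.0 equiv), CH2Cl2, −78 °C; evaporate, use crude
Reagents that add atoms: sulfuryl chloride, O=S(=O)(Cl)Cl
Why: Chlorinolysis of an O,S-acetal with sulfuryl chloride, the method used for acid-sensitive alkoxymethyl chlorides such as p-methoxybenzyl chloromethyl ether: sulfur is chlorinated, MeSCl leaves and chloride captures the oxocarbenium ion at −78 °C; the by-products are volatile.

Step 4
Reactants: 5 furfural
Product: 7 5-hydroxyfuran-2(5H)-one, via furfural endoperoxide 6 (not isolated)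
Conditions: O2, hν (visible), rose bengal (cat.), MeOH, rt
Reagents that add atoms: dioxygen, O=O
Why: Dye-sensitised photo-oxygenation: singlet oxygen adds [4+2] across the furan, and methanolysis of the endoperoxide expels the formyl carbon as methyl formate, a long-established route to this hydroxybutenolide.

Step 5
Reactants: 7 5-hydroxyfuran-2(5H)-one; 8 (−)-menthol
Product: 9 (5R)-5-{[(1R,2S,5R)-5-methyl-2-(propan-2-yl)cyclohexyl]oxy}furan-2(5H)-one
Conditions: p-TsOH (cat.), toluene, reflux (−H2O); crystallise from petroleum ether; mother liquor re-equilibrated (p-TsOH) and recrystallised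
Reagents that add atoms: none
Why: Acid-catalysed acetalisation of the pseudo-acid gives both C5 epimers, which interconvert under the acid; the (5R) diastereomer crystallises, so the acetal centre is set by crystallisation-driven resolution against the fixed centres of menthol.

Step 6
Reactants: 4 rac-chloromethyl [4-(benzyloxy)-3-methoxyphenyl](trimethylsilyl)methyl ether; 9 (5R)-5-menthyloxyfuran-2(5H)-one
Product: 11 (3R,3aS,6R,6aR)-6-[4-(benzyloxy)-3-methoxyphenyl]-3-[(1R,2S,5R)-menthyloxy]tetrahydro-1H,3H-furo[3,4-c]furan-1-one, via carbonyl ylide 10 (not isolated)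
Conditions: CsF (anhydrous, 3 equiv), MeCN, rt; 4 (1.5 equiv) added slowly
Reagents that add atoms: none
Why: Fluoride attacks silicon of 4 and chloride leaves in a 1,3-elimination, giving the non-stabilised carbonyl ylide 10, ArCH=O(+)–CH2(−), which is trapped as it forms by the electron-poor alkene of 9; the closest known reaction type is the fluoride-induced (3+2) cycloaddition of carbonyl ylides from chloromethyl α-silylbenzyl ethers with acrylates, fumarates and maleimides, and 9 is an established dipolarophile for diazoalkanes, nitrones, nitrile oxides and azomethine ylides. The tetrahydrofuran ring closes in a concerted suprafacial [π4s+π2s] cycloaddition in which C7–C8 and C9'–C8' form together, so no stepwise exo or endo ring-closure mode is involved. C8 and C8' are set by the face of the alkene that is attacked: the menthyloxy group on the acetal carbon shields its own face and the dipole adds anti to it, as other dipoles do with 9, and because the addition is suprafacial on a cis ring alkene the C9 and C7' arms are necessarily cis. C7 is set by the exo approach in which the aryl group points away from the lactone ring, giving aryl trans to the C8 carbonyl; if some endo adduct forms, the p-alkoxybenzylic C7–O bond can ionise reversibly under the acid of step 7 and re-close to the more stable trans arrangement. The step needs regioselectivity, benzylic terminus to the α-carbon (C8) and CH2 terminus to the β-carbon (C8'): the ylide HOMO has its larger coefficient on the unsubstituted carbon because the aryl group delocalises the other terminus, the butenolide LUMO is largest at the β-carbon, and the bulkier benzylic terminus is kept away from the acetal substituent. The racemic centre of 4 is erased in the planar ylide, so only 9 controls the outcome; slow addition of excess 4 keeps the short-lived ylide in contact with 9.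

Step 7
Reactants: 11 cycloadduct (menthyl acetal lactone)
Product: 12 (3aS,6R,6aR)-6-[4-(benzyloxy)-3-methoxyphenyl]-3-hydroxytetrahydro-1H,3H-furo[3,4-c]furan-1-one (lactol, both C3 epimers)
Conditions: 2 M aq. HCl, 1,4-dioxane, 50 °C
Reagents that add atoms: water, O
Why: Acid hydrolysis of the mixed alkoxy/acyloxy acetal (a pseudo-ester) frees menthol for recovery and leaves the lactol, the ring tautomer of the cis aldehyde acid, in which C8' is not enolisable; any reversible opening of the benzylic C7–O bond returns to the more stable 7,8-trans arrangement, the one wanted.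

Step 8
Reactants: 13 4-bromo-2-methoxyphenol
Product: 14 1-(benzyloxy)-4-bromo-2-methoxybenzene
Conditions: BnBr, K2CO3, acetone, reflux
Reagents that add atoms: benzyl bromide, BrCc1ccccc1
Why: Williamson ether synthesis on a phenol; the aryl bromide is untouched.

Step 9
Reactants: 12 lactol; 14 1-(benzyloxy)-4-bromo-2-methoxybenzene
Product: 17 (3aS,6R,6aR)-3,6-bis[4-(benzyloxy)-3-methoxyphenyl]tetrahydro-1H,3H-furo[3,4-c]furan-1-one (both C3 epimers), via aryl Grignard reagent 15 (not isolated), via hydroxy acid 16 (not isolated)
Conditions: 14, Mg, THF, reflux; then 12 (3 equiv ArMgBr per 12), THF, −20 °C → rt; 1 M HCl, rt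
Reagents that add atoms: none
Why: Grignard formation, then addition to a pseudo-acid: the first equivalent deprotonates the lactol, which opens to the magnesium carboxylate aldehyde, and the second adds to the aldehyde faster than it can be enolised (the behaviour known for hydroxybutenolides and 3-hydroxyphthalide); acid work-up closes the γ-lactone. The C7' centre is left uncontrolled on purpose, since step 10 removes it.

Step 10
Reactants: 17 bis-benzyl γ-aryl lactone
Product: 18 (2R,3R,4S)-2-(4-hydroxy-3-methoxyphenyl)-4-(4-hydroxy-3-methoxybenzyl)tetrahydrofuran-3-carboxylic acid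
Conditions: H2 (1 atm), 10% Pd/C, EtOAc–MeOH, rt; stopped when the lactone is consumed
Reagents that add atoms: none
Why: Palladium-catalysed hydrogenolysis cleaves the benzylic acyloxy C7'–O bond of the γ-aryl lactone and both aryl benzyl ethers, the two most readily cleaved classes of benzylic C–O bond, while the benzylic alkyl ether bond C7–O of the ring reacts more slowly. No stereocentre of the target is touched and the uncontrolled C7' centre disappears.

Step 11
Reactants: 18 carboxylic acid
Product: 19 [(2R,3S,4S)-2-(4-hydroxy-3-methoxyphenyl)-4-(4-hydroxy-3-methoxybenzyl)tetrahydrofuran-3-yl]methanol, (7R,8S,8'S)-lariciresinol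
Conditions: BH3·THF (excess), THF, 0 °C → rt; MeOH
Reagents that add atoms: none
Why: Borane reduces a carboxylic acid selectively through its acyloxyborane; the phenols only consume hydride as aryl borates, which methanolysis returns, and the ring ether is inert.

Step 12
Reactants: 19 (7R,8S,8'S)-lariciresinol; 20 4-hydroxybenzoic acid
Product: 21 agastinol, [(2R,3S,4S)-2-(4-hydroxy-3-methoxyphenyl)-4-(4-hydroxy-3-methoxybenzyl)tetrahydrofuran-3-yl]methyl 4-hydroxybenzoate
Conditions: PPh3, DIAD, THF, 0 °C → rt
Reagents that add atoms: none
Why: Mitsunobu esterification: only the aliphatic primary hydroxyl forms an alkoxyphosphonium ion, and it is displaced by the carboxylate, the most acidic pronucleophile present (pKa about 4.5 against about 10 for the phenols), as in the known chemoselective esterification of phenolic acids with phenolic alcohols. C9 is not stereogenic, so the inversion has no consequence.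

## Compound list

1 | 4-(benzyloxy)-3-methoxybenzaldehyde (O-benzylvanillin) | COc1cc(C=O)ccc1OCc1ccccc1 | starting material
2 | rac-[4-(benzyloxy)-3-methoxyphenyl](trimethylsilyl)methanol | COc1cc(C(O)[Si](C)(C)C)ccc1OCc1ccccc1 | intermediate
3 | rac-{[4-(benzyloxy)-3-methoxyphenyl][(methylsulfanyl)methoxy]methyl}trimethylsilane | COc1cc(C(OCSC)[Si](C)(C)C)ccc1OCc1ccccc1 | intermediate
4 | rac-chloromethyl [4-(benzyloxy)-3-methoxyphenyl](trimethylsilyl)methyl ether | ClCOC(c1ccc(OCc2ccccc2)c(OC)c1)[Si](C)(C)C | intermediate
5 | furfural | O=Cc1ccco1 | starting material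
6 | furfural endoperoxide (2,3,7-trioxabicyclo[2.2.1]hept-5-ene-1-carbaldehyde, racemic) | O=CC12OOC(O1)C=C2 | intermediate (not isolated)
7 | 5-hydroxyfuran-2(5H)-one (racemic) | O=C1C=CC(O)O1 | intermediate
8 | (−)-menthol, (1R,2S,5R) | CC(C)[C@@H]1CC[C@@H](C)C[C@H]1O | starting material
9 | (5R)-5-[(1R,2S,5R)-menthyloxy]furan-2(5H)-one | O=C1O[C@@H](O[C@@H]2C[C@H](C)CC[C@H]2C(C)C)C=C1 | intermediate
10 | carbonyl ylide, [4-(benzyloxy)-3-methoxybenzylidene]oxonium methylide | [CH2-][O+]=Cc1ccc(OCc2ccccc2)c(OC)c1 | intermediate (not isolated)
11 | (3R,3aS,6R,6aR)-6-[4-(benzyloxy)-3-methoxyphenyl]-3-[(1R,2S,5R)-menthyloxy]tetrahydro-1H,3H-furo[3,4-c]furan-1-one (cis-fused; aryl exo; menthyloxy trans to the C8'–C9' bond) | O=C1O[C@@H](O[C@@H]3C[C@H](C)CC[C@H]3C(C)C)[C@@H]2CO[C@@H](c3ccc(OCc4ccccc4)c(OC)c3)[C@H]12 | intermediate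
12 | (3aS,6R,6aR)-6-[4-(benzyloxy)-3-methoxyphenyl]-3-hydroxytetrahydro-1H,3H-furo[3,4-c]furan-1-one (lactol, C3 epimers) | O=C1OC(O)[C@@H]2CO[C@@H](c3ccc(OCc4ccccc4)c(OC)c3)[C@H]12 | intermediate
13 | 4-bromo-2-methoxyphenol | COc1cc(Br)ccc1O | starting material
14 | 1-(benzyloxy)-4-bromo-2-methoxybenzene | COc1cc(Br)ccc1OCc1ccccc1 | intermediate
15 | [4-(benzyloxy)-3-methoxyphenyl]magnesium bromide | COc1cc([Mg]Br)ccc1OCc1ccccc1 | intermediate (not isolated)
16 | (2R,3R,4S)-2-[4-(benzyloxy)-3-methoxyphenyl]-4-{[4-(benzyloxy)-3-methoxyphenyl](hydroxy)methyl}tetrahydrofuran-3-carboxylic acid (carbinol epimers) | OC(c1ccc(OCc2ccccc2)c(OC)c1)[C@@H]1CO[C@@H](c2ccc(OCc3ccccc3)c(OC)c2)[C@@H]1C(=O)O | intermediate (not isolated)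
17 | (3aS,6R,6aR)-3,6-bis[4-(benzyloxy)-3-methoxyphenyl]tetrahydro-1H,3H-furo[3,4-c]furan-1-one (C3 epimers) | O=C1OC(c3ccc(OCc4ccccc4)c(OC)c3)[C@@H]2CO[C@@H](c3ccc(OCc4ccccc4)c(OC)c3)[C@H]12 | intermediate
18 | (2R,3R,4S)-2-(4-hydroxy-3-methoxyphenyl)-4-(4-hydroxy-3-methoxybenzyl)tetrahydrofuran-3-carboxylic acid | COc1cc(C[C@@H]2CO[C@@H](c3ccc(O)c(OC)c3)[C@@H]2C(=O)O)ccc1O | intermediate
19 | (7R,8S,8'S)-lariciresinol, [(2R,3S,4S)-2-(4-hydroxy-3-methoxyphenyl)-4-(4-hydroxy-3-methoxybenzyl)tetrahydrofuran-3-yl]methanol | COc1cc(C[C@@H]2CO[C@@H](c3ccc(O)c(OC)c3)[C@@H]2CO)ccc1O | intermediate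
20 | 4-hydroxybenzoic acid | O=C(O)c1ccc(O)cc1 | starting material
21 | agastinol | COc1cc(C[C@@H]2CO[C@@H](c3ccc(O)c(OC)c3)[C@@H]2COC(=O)c2ccc(O)cc2)ccc1O | target

## Step count and weak points

Total: 12 steps. Longest linear sequence: 9 steps (steps 1, 2, 3, 6, 7, 9, 10, 11, 12 from 1).

**Step 6 (key step).** The dipole may add with the reverse regiochemistry (benzylic terminus to C8'), since the frontier-orbital and steric arguments are untested on this pair. The short-lived ylide may collapse before it meets the moderately reactive butenolide. Fluoride may slowly epimerise the acetal centre of 9 and erode facial purity. Incomplete exo selectivity at C7 is the least serious, because acid equilibration corrects it.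
Fallback (sets out from 7 and 1, returns at 19): the ring is built by the tandem conjugate addition–aldol chemistry established for menthyloxybutenolides. It needs the mirror-image auxiliary, because the carbanion now brings C7' rather than C9' to C8'.
- Acetalisation of 7 with (+)-menthol and crystallisation gives (5S)-5-[(1S,2R,5S)-menthyloxy]furan-2(5H)-one F1.
- 1 and thiophenol (BF3·OEt2) give [4-(benzyloxy)-3-methoxyphenyl]bis(phenylsulfanyl)methane F2.
- Lithiated F2 (n-BuLi, THF, −78 °C) adds to C8' of F1 anti to the menthyloxy group, and the lactone enolate is trapped at C8, trans to the new substituent, with a second portion of 1, giving the hydroxybenzyl thioacetal lactone F3.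
- LiAlH4 reduces the lactone and acetal carbons to the thioacetal triol F4.
- Catalytic camphorsulfonic acid ionises the benzylic C7 alcohol and the C9' hydroxyl closes the ring under thermodynamic control (7,8-trans), giving the thioacetal tetrahydrofuran F5.
- Raney nickel removes the phenylsulfanyl groups to give 4,4'-di-O-benzyl-(7R,8S,8'S)-lariciresinol F6, and a brief hydrogenolysis (H2, Pd/C) gives 19.

**Step 1.** The α-silyl alkoxide may undergo Brook rearrangement (silyl shift from carbon to oxygen), favoured by the HMPA needed to make the reagent; the resulting carbanion is then protonated or adds to more aldehyde.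
Fallback (sets out from 1, returns at 2): the acylsilane route.
- 1 and propane-1,3-dithiol (BF3·OEt2) give 2-[4-(benzyloxy)-3-methoxyphenyl]-1,3-dithiane F7.
- n-BuLi then Me3SiCl give [2-(4-(benzyloxy)-3-methoxyphenyl)-1,3-dithian-2-yl]trimethylsilane F8.
- Thioacetal hydrolysis (HgCl2, HgO, aq. MeCN) gives the aroylsilane [4-(benzyloxy)-3-methoxyphenyl](trimethylsilyl)methanone F9.
- NaBH4 reduces F9 to 2.

**Step 3.** Electrophilic chlorination or sulfenylation of the activated ring may compete, and the chloromethyl ether may solvolyse or self-alkylate on handling.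
Fallback (sets out from 2, returns at 4): direct chloromethylation of alcohol 2 with paraformaldehyde and chlorotrimethylsilane (CH2Cl2, 0 °C), i.e. hemiformal formation and chlorination in place of sulfide cleavage. It bypasses 3 and makes no new compound. It is kept in reserve because it is more acidic.

**Step 10.** Over-reduction may occur: hydrogenolytic opening of the benzylic C7–O ring bond before the lactone C7'–O bond is fully cleaved.
Fallback (sets out from 12 and 14, returns at 19): C7' is arylated at the CH2 oxidation level by reductive coupling of a tosylhydrazone with a boronic acid, so that no benzylic C7'–O bond is ever formed.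
- 12 is alkylated on its carboxylate (MeI, KHCO3, DMF) to methyl (2R,3R,4S)-2-[4-(benzyloxy)-3-methoxyphenyl]-4-formyltetrahydrofuran-3-carboxylate F10.
- Tosylhydrazide gives the tosylhydrazone F11.
- 14 is converted (n-BuLi; B(OiPr)3; H3O+) into [4-(benzyloxy)-3-methoxyphenyl]boronic acid F12.
- F11 and F12 (K2CO3, dioxane, 110 °C) give methyl (2R,3R,4S)-2-[4-(benzyloxy)-3-methoxyphenyl]-4-[4-(benzyloxy)-3-methoxybenzyl]tetrahydrofuran-3-carboxylate F13.
- A short hydrogenolysis that only has to cleave aryl benzyl ethers gives the bisphenol methyl ester F14, and LiAlH4 reduces it to 19.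

**Step 12.** Chemoselectivity may be lost: phenol oxygens may take part as nucleophiles, or the hydroxy acid may self-condense.
Fallback (sets out from 19 and 20, returns at 21): phenols are masked with a group that is removed without hydrogen or acid.
- 19 with allyl bromide and K2CO3 (acetone) gives 4,4'-di-O-allyl-lariciresinol F15.
- 20 is converted by allylation and saponification of the allyl ester into 4-(prop-2-en-1-yloxy)benzoic acid F16.
- Carbodiimide coupling (EDC, DMAP) of F15 and F16 gives tri-O-allyl agastinol F17.
- Pd(PPh3)4 with morpholine removes the three allyl groups to give 21.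

## Further compounds

F1 | step 6 | (5S)-5-[(1S,2R,5S)-menthyloxy]furan-2(5H)-one | O=C1O[C@H](O[C@H]2C[C@@H](C)CC[C@@H]2C(C)C)C=C1
F2 | step 6 | [4-(benzyloxy)-3-methoxyphenyl]bis(phenylsulfanyl)methane | COc1cc(C(Sc2ccccc2)Sc2ccccc2)ccc1OCc1ccccc1
F3 | step 6 | hydroxybenzyl thioacetal lactone (tandem adduct; thioacetal arm anti to menthyloxy, carbinol arm trans to it, carbinol epimers) | O=C1O[C@H](O[C@H]2C[C@@H](C)CC[C@@H]2C(C)C)[C@@H](C(Sc2ccccc2)(Sc2ccccc2)c2ccc(OCc3ccccc3)c(OC)c2)[C@@H]1C(O)c1ccc(OCc2ccccc2)c(OC)c1
F4 | step 6 | thioacetal triol | OC[C@@H](C(Sc1ccccc1)(Sc1ccccc1)c1ccc(OCc2ccccc2)c(OC)c1)[C@@H](CO)C(O)c1ccc(OCc2ccccc2)c(OC)c1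
F5 | step 6 | thioacetal tetrahydrofuran (7,7-bis(phenylsulfanyl) derivative of F6) | COc1cc(C(Sc2ccccc2)(Sc2ccccc2)[C@@H]2CO[C@@H](c3ccc(OCc4ccccc4)c(OC)c3)[C@@H]2CO)ccc1OCc1ccccc1
F6 | step 6 | 4,4'-di-O-benzyl-(7R,8S,8'S)-lariciresinol | COc1cc(C[C@@H]2CO[C@@H](c3ccc(OCc4ccccc4)c(OC)c3)[C@@H]2CO)ccc1OCc1ccccc1
F7 | step 1 | 2-[4-(benzyloxy)-3-methoxyphenyl]-1,3-dithiane | COc1cc(C2SCCCS2)ccc1OCc1ccccc1
F8 | step 1 | [2-(4-(benzyloxy)-3-methoxyphenyl)-1,3-dithian-2-yl]trimethylsilane | COc1cc(C2([Si](C)(C)C)SCCCS2)ccc1OCc1ccccc1
F9 | step 1 | [4-(benzyloxy)-3-methoxyphenyl](trimethylsilyl)methanone | COc1cc(C(=O)[Si](C)(C)C)ccc1OCc1ccccc1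
F0 | step 3 | none | none
F10 | step 10 | methyl (2R,3R,4S)-2-[4-(benzyloxy)-3-methoxyphenyl]-4-formyltetrahydrofuran-3-carboxylate | O=C[C@@H]1CO[C@@H](c2ccc(OCc3ccccc3)c(OC)c2)[C@@H]1C(=O)OC
F11 | step 10 | tosylhydrazone of F10 | Cc1ccc(S(=O)(=O)N/N=C/[C@@H]2CO[C@@H](c3ccc(OCc4ccccc4)c(OC)c3)[C@@H]2C(=O)OC)cc1
F12 | step 10 | [4-(benzyloxy)-3-methoxyphenyl]boronic acid | COc1cc(B(O)O)ccc1OCc1ccccc1
F13 | step 10 | methyl (2R,3R,4S)-2-[4-(benzyloxy)-3-methoxyphenyl]-4-[4-(benzyloxy)-3-methoxybenzyl]tetrahydrofuran-3-carboxylate | COc1cc(C[C@@H]2CO[C@@H](c3ccc(OCc4ccccc4)c(OC)c3)[C@@H]2C(=O)OC)ccc1OCc1ccccc1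
F14 | step 10 | methyl (2R,3R,4S)-2-(4-hydroxy-3-methoxyphenyl)-4-(4-hydroxy-3-methoxybenzyl)tetrahydrofuran-3-carboxylate | COc1cc(C[C@@H]2CO[C@@H](c3ccc(O)c(OC)c3)[C@@H]2C(=O)OC)ccc1O
F15 | step 12 | 4,4'-di-O-allyl-(7R,8S,8'S)-lariciresinol | COc1cc(C[C@@H]2CO[C@@H](c3ccc(OCC=C)c(OC)c3)[C@@H]2CO)ccc1OCC=C
F16 | step 12 | 4-(prop-2-en-1-yloxy)benzoic acid | C=CCOc1ccc(C(=O)O)cc1
F17 | step 12 | tri-O-allyl agastinol | COc1cc(C[C@@H]2CO[C@@H](c3ccc(OCC=C)c(OC)c3)[C@@H]2COC(=O)c2ccc(OCC=C)cc2)ccc1OCC=C
A1 | alternative 1 | 3-methoxy-4-[(triisopropylsilyl)oxy]benzaldehyde (also used in alternative 3) | COc1cc(C=O)ccc1O[Si](C(C)C)(C(C)C)C(C)C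
A2 | alternative 1 | methyl (E)-4-[(tert-butyldimethylsilyl)oxy]-2-[(4,4,5,5-tetramethyl-1,3,2-dioxaborolan-2-yl)methyl]but-2-enoate | COC(=O)/C(CB1OC(C)(C)C(C)(C)O1)=C/CO[Si](C)(C)C(C)(C)C
A3 | alternative 1 | trans-γ-aryl-β-(silyloxymethyl)-α-methylene-γ-butyrolactone, C7 and C8 as in the target | C=C1C(=O)O[C@@H](c2ccc(O[Si](C(C)C)(C(C)C)C(C)C)c(OC)c2)[C@@H]1CO[Si](C)(C)C(C)(C)C
A4 | alternative 2 | prop-2-yn-1-ol | C#CCO
A5 | alternative 2 | diethyl 2-{3-methoxy-4-[(triisopropylsilyl)oxy]benzylidene}malonate | CCOC(=O)C(=Cc1ccc(O[Si](C(C)C)(C(C)C)C(C)C)c(OC)c1)C(=O)OCC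
A6 | alternative 2 | (4-iodo-2-methoxyphenoxy)triisopropylsilane | COc1cc(I)ccc1O[Si](C(C)C)(C(C)C)C(C)C
A7 | alternative 2 | diethyl 2-aryl-4-[(Z)-arylmethylene]tetrahydrofuran-3,3-dicarboxylate, C7 as in the target | CCOC(=O)C1(C(=O)OCC)[C@H](c2ccc(O[Si](C(C)C)(C(C)C)C(C)C)c(OC)c2)OC/C1=C\c1ccc(O[Si](C(C)C)(C(C)C)C(C)C)c(OC)c1
A8 | alternative 3 | 5-{3-methoxy-4-[(triisopropylsilyl)oxy]phenyl}furan-2(5H)-one, C7 as in the target | O=C1O[C@@H](c2ccc(O[Si](C(C)C)(C(C)C)C(C)C)c(OC)c2)C=C1
A9 | alternative 3 | [(isopropoxydimethylsilyl)methyl]magnesium chloride | CC(C)O[Si](C)(C)C[Mg]Cl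
A10 | alternative 3 | (E)-α-arylidene-β-(silylmethyl)-γ-aryl butyrolactone, C7 and C8 as in the target | O=C1O[C@@H](c2ccc(O[Si](C(C)C)(C(C)C)C(C)C)c(OC)c2)[C@H](C[Si](C)(C)OC(C)C)/C1=C\c1ccc(O[Si](C(C)C)(C(C)C)C(C)C)c(OC)c1
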